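(Its constants stand for no real mixture; the rest is arithmetic.)

Minutes of the meeting on this flask. The chair set two clocks side by side: the life of D against E at the charged strength of E is 23.8 s, far shorter than the run of 15 h.

E 0.30 M; D 1.50 equiv (in portions, 2); time 15 h; the portions of D follow each other after 30 s, the first at the start

1. why nothing more happens at 15 h, or that something still does (it is still moving / all of E has reacted / D has run out first)
2. how much of the E has reacted by 15 h
3. how much D.E.D there is at 15 h, in percent of the E charged
4. how much E.D there is at 15 h, in percent of the E charged

- what has gone from E into another species counts as reacted, even if it can come back
- the reaction counts as stopped when no species that holds the E changes by six tenths of a point or more over the second half of the time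
- run time (flask): 15 h

The chair recalled the chemistry. E takes up D in turn, giving E.D, then D.E.D, then Z. E also exchanges with G, and D.E.D exchanges with J.

    D.E.D ⇌ J (K1 = 0.61, k1 = 0.00307 /s)
    E ⇌ G (K2 = 0.438, k2 = 0.00292 /s)
    D + D.E.D → Z (k3 = 0.0631 /M/s)
    D + E.D → D.E.D (k4 = 0.111 /M/s)
    E + D → E.D (k5 = 0.140 /M/s)

The secretary proposed counting turnovers. Each addition spends one D. So this flask pays for 1.50 additions per E, fewer than the 3 of a full Z, and she named D the limiting reagent. She pictured the additions falling on each E at random around that mean, as a Poisson count. The picture is rough. It treats the addition constants as equal, though the first and last differ by a factor of 2.22, and it ignores the stop at Z and the E held as G. She accepted that roughness.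

She then defined the idle share, the part of E with no addition, as the exponential of minus the count: 22.3%. The share with one addition is the count times the idle share, which gives E.D at 33.5%. E and G relax with a half-life of 1.21 min, shorter than the run, so she divided the idle part between them, with G at 0.438 times E. Her conversion was 84.5%. She committed to no figure for D.E.D.

The forecast was then read: D has run out first, conversion 87.5%, D.E.D 22.8%, E.D 29.6%. Its ground was that “Afterwards only the two equilibria settle”. It stood above the secretary on conversion and below her on E.D.

The simulation gives D has run out first, with 0% of D left at 15.0 h, conversion 87.5%, D.E.D 22.8% and E.D 29.7%. The forecast holds; it would fail on D.E.D if D stood at 1.17 equiv or 2.55 equiv, where that answer has moved by 5 points. In this flask, E and G together hold 18.0%, less than the idle share of 22.3%.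

On a second flask with 0.600 equiv of D, the idle share is 54.9%, which gives conversion 61.8% and E.D 32.9%. That flask computes to conversion 62.7% and E.D 34.1%.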